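Early on, while the nucleophile still runs in, I watch one thing in this flask: where each acid set free ends up.

    electrophile + nucleophile ⇌ acid set free + target (K1 = 0.240, k1 = 500 M⁻¹ s⁻¹)
    nucleophile + acid set free ⇌ protonated nucleophile, settled at all times (K2 = 2.8 × 10⁵ M⁻¹)
    acid set free + free base ⇌ salt of the base, settled at all times (K3 = 21000 M⁻¹)
    electrophile + target → side product (k4 = 61.0 M⁻¹ s⁻¹)
    gas ⇌ free base, rate k5*(csat - [free base]) (k5 = 0.407 s⁻¹, csat = 0.19 mM)

electrophile 0.0010 M; nucleophile 1.00 mM (fed, over 1.2 s); gas 0.19 mM (held); time 8.0 s

- percentages count the electrophile that a species holds: one side product counts as two
- at the start none of free base is dissolved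
- run time (flask): 8.0 s

- part of the electrophile that has reacted at 8.0 s
- share of the unused nucleophile that is free and not bound as protonated nucleophile, at 8.0 s

Each turn of step 1 sets free one acid, and the nucleophile binds it more tightly than the free base does, so I charge two nucleophiles per turn. Here 50.0% is my two-for-one ceiling, the nucleophile charge divided by two and by the electrophile charge: the part of the electrophile that step 1 turns if every turn costs two nucleophiles. Two nucleophiles per electrophile ask for more than was charged, so the nucleophile is the limiting reagent.

Now the settings. More nucleophile lifts the ceiling in proportion; more electrophile lowers it in proportion. The gas I leave out of the ceiling, since the free base it supplies binds the acid less tightly than the nucleophile does. The side step I keep: the target's half-life by it alone is 11 s, against a run of 8.0 s. With electrophile and target held at what the ceiling leaves, it takes a further 10.4% of the electrophile after the feed, and that turn sets free no acid. So I commit to 60.4% reacted, and to no figure for the free share.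

The forecast says 58% and 16%, starting from this: “Each electrophile consumed early on also ties up a second nucleophile as its protonated form”. Its figure for the electrophile stands below mine.

The flask gives 58.0% and 17.4%. At 1.45 s the forward rate of step 1 uses electrophile 17 times as fast as the side step. At 8.00 s step 1 relaxes, both ways together, with a half-life of 0.608 s, short against the time. The speed of the gas transfer makes no difference to the part reacted, while the charges rank nucleophile (12 points), then electrophile (9.1 points). At 8.00 s in this flask, acid in its free and bound forms comes to 49.4% of the electrophile charged, level with the ceiling. The neighbour charged with 0.0017 M of electrophile has a ceiling of 29.4% and at 8.00 s holds acid, free and bound forms together, at 31.6% of its electrophile charge.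

All constants are invented; no experiment stands behind them.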